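**Strategy.** The synthesis rests on making ring A de novo by cutting C4a–C8a and C5–C6. A thermal Danheiser benzannulation between 3-methoxy-2-prenylcyclobutenone and a chiral methyl ynol ether assembles the benzene ring in one operation. It exploits the fact that all six ring-A carbons differ (C4a bears C4, C5 OMe, C6 prenyl, C7 OMe, C8 H, C8a the ring oxygen O1): the cyclobutenone supplies C6, C7, C8 and C8a, the alkyne C4a and C5, and only the C8a hydroxyl emerges free for pyran closure. The ynol ether already holds C4, the R-configured C3 with the silyl-protected chromene ring B, and C2 as a silyl ether.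

Key step: step 11

Remarks on the chemistry:
- Locants (C2, C3, C4a, 4' and so on) follow the isoflavan numbering of the target. Ar = 2,2-dimethyl-5-[(triisopropylsilyl)oxy]-2H-chromen-8-yl.
- The ring-B phenol is carried as a triisopropylsilyl ether so that it survives the organolithium and alkoxide steps. The C2 oxygen is a tert-butyldimethylsilyl ether so that mild acid can remove it alone.
- The hydroxy ketone formed in step 8 equilibrates with its five-membered cyclic hemiketal; it is drawn and named in the open form.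
- The (R)-ligand in step 7 is chosen by analogy with the known facial preference for cyclic enones and lactones; the sense is to be confirmed on the lactone.
- Ketene for step 2 is generated outside the flask by pyrolysis of acetone.

Step 1
Reactants: 1 chloroacetaldehyde dimethyl acetal; 2 prenyl bromide
Product: 4 1-methoxy-5-methylhex-4-en-1-yne, via sodium methoxyacetylide 3 (not isolated)
Conditions: NaNH2 (3 equiv), liq. NH3, −33 °C; then 2, −33 °C → rt
Reagents that add atoms: none
Why: Sodium amide converts the chloroacetal by loss of methanol, loss of HCl and deprotonation into NaC≡COMe, which is alkylated at the primary carbon of the allylic bromide by SN2 substitution (the classical acetal route to 1-alkoxy-1-alkynes).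

Step 2
Reactants: 4 1-methoxy-5-methylhex-4-en-1-yne
Product: 5 3-methoxy-2-(3-methylbut-2-en-1-yl)cyclobut-2-en-1-one
Conditions: ketene (gas, from acetone pyrolysis), CH2Cl2, 0 °C → rt
Reagents that add atoms: ketene, C=C=O
Why: Thermal ketene–alkynyl ether [2+2] cycloaddition, in which the alkyne carbon remote from oxygen bonds to the ketene carbonyl carbon, should put prenyl on C2 and methoxy on C3, the isolated trisubstituted alkene being far less ketenophilic.

Step 3
Reactants: 6 4-bromoresorcinol
Product: 7 2-bromo-5-[(triisopropylsilyl)oxy]phenol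
Conditions: TIPSCl (1.0 equiv), imidazole, CH2Cl2, 0 °C
Reagents that add atoms: triisopropylsilyl chloride, CC(C)[Si](Cl)(C(C)C)C(C)C
Why: Regioselective phenol silylation, in which the bulky silyl chloride should take the hydroxyl para to bromine (flanked by two C–H) in preference to the one shielded by the ortho bromine.

Step 4
Reactants: 7 2-bromo-5-[(triisopropylsilyl)oxy]phenol; 8 3-chloro-3-methylbut-1-yne
Product: 9 [4-bromo-3-(2-methylbut-3-yn-2-yloxy)phenoxy]triisopropylsilane
Conditions: CuCl2·2H2O (cat.), DBU, MeCN, 0 °C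
Reagents that add atoms: none
Why: Copper-catalysed propargylic etherification, in which the copper acetylide of the tertiary chloride ionises and the phenoxide is captured at the tertiary carbon; ortho-substituted phenols are tolerated.

Step 5
Reactants: 9 [4-bromo-3-(2-methylbut-3-yn-2-yloxy)phenoxy]triisopropylsilane
Product: 12 [(8-bromo-2,2-dimethyl-2H-chromen-5-yl)oxy]triisopropylsilane, via allenylphenol 10 (not isolated), via quinone methide 11 (not isolated)
Conditions: o-xylene, 140 °C
Reagents that add atoms: none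
Why: The aromatic propargyl Claisen rearrangement can only reach the one free ortho carbon (the other bears bromine), and the allenylphenol should close to the 2H-chromene by 1,5-hydrogen shift and oxa-6π electrocyclisation, which fixes the pyran oxygen next to the C–Br carbon.

Step 6
Reactants: 12 [(8-bromo-2,2-dimethyl-2H-chromen-5-yl)oxy]triisopropylsilane
Product: 15 Ar–B(OH)2 (arylboronic acid), via aryllithium 13 (not isolated), via lithium triisopropoxyborate 14 (not isolated)
Conditions: n-BuLi, THF, −78 °C; B(OiPr)3, −78 → 0 °C; dil. aq HCl to pH 6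
Reagents that add atoms: triisopropyl borate, CC(C)OB(OC(C)C)OC(C)C; water, O
Why: Bromine–lithium exchange followed by borylation and mild hydrolysis is the standard route to arylboronic acids, and the aryllithium is stabilised by the ortho ether oxygen while the para silyl ether is too remote to migrate.

Step 7
Reactants: 15 Ar–B(OH)2; 16 furan-2(5H)-one
Product: 17 (4R)-4-Ar-dihydrofuran-2(3H)-one
Conditions: [Rh(OH)((R)-BINAP)]2 (cat.), 15 (2 equiv), dioxane/H2O 10:1, 40 °C
Reagents that add atoms: none
Why: Hayashi–Miyaura conjugate arylation, in which the aryl–rhodium species inserts the butenolide C=C on the enantioface left open by (R)-BINAP and water hydrolyses the rhodium enolate, should set the later C3 as R (the ligand controls the face).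

Step 8
Reactants: 17 (4R)-4-Ar-dihydrofuran-2(3H)-one
Product: 18 (4R)-5-hydroxy-1-methoxy-4-Ar-pentan-2-one
Conditions: Bu3SnCH2OMe, n-BuLi, THF, −78 °C; then 17, −78 °C; AcOH quench at −78 °C
Reagents that add atoms: tributyl(methoxymethyl)stannane, CCCC[Sn](CCCC)(CCCC)COC
Why: Tin–lithium exchange gives methoxymethyllithium, which should add only once to the lactone because the lithium hemiketal alkoxide is stable at −78 °C (organolithium mono-addition to a lactone); the stereocentre is beta to the carbonyl and cannot epimerise.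

Step 9
Reactants: 18 (4R)-5-hydroxy-1-methoxy-4-Ar-pentan-2-one
Product: 19 (4R)-5-[(tert-butyldimethylsilyl)oxy]-1-methoxy-4-Ar-pentan-2-one
Conditions: TBSCl, imidazole, DMF, 0 °C → rt
Reagents that add atoms: tert-butyldimethylsilyl chloride, CC(C)(C)[Si](C)(C)Cl
Why: Standard silylation, in which the open-chain primary alcohol reacts much faster than the hindered hemiketal hydroxyl and so drains the ring–chain equilibrium to the keto silyl ether.

Step 10
Reactants: 19 (4R)-5-[(tert-butyldimethylsilyl)oxy]-1-methoxy-4-Ar-pentan-2-one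
Product: 21 tert-butyl{[(2R)-5-methoxy-2-Ar-pent-4-yn-1-yl]oxy}dimethylsilane, via enol triflate 20 (not isolated)
Conditions: LiN(SiMe3)2, THF, −78 °C; PhNTf2, DMPU, −78 → 0 °C; then KOtBu, −78 °C; aq NH4Cl
Reagents that add atoms: none
Why: Conversion of an alpha-alkoxy ketone into an ynol ether through its enol triflate: lithium-chelated deprotonation at the unbranched, inductively activated methoxy-bearing methylene should give the Z-triflate, whose vinylic hydrogen is anti to the triflate so that tert-butoxide effects E2 elimination at −78 °C.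

Step 11
Reactants: 21 tert-butyl{[(2R)-5-methoxy-2-Ar-pent-4-yn-1-yl]oxy}dimethylsilane; 5 3-methoxy-2-(3-methylbut-2-en-1-yl)cyclobut-2-en-1-one
Product: 26 2-{(2R)-3-[(tert-butyldimethylsilyl)oxy]-2-Ar-propyl}-3,5-dimethoxy-4-(3-methylbut-2-en-1-yl)phenol, via vinylketene 22 (not isolated), via vinylcyclobutenone 23 (not isolated), via dienylketene 24 (not isolated), via cyclohexadienone 25 (not isolated)
Conditions: 5 (1.3 equiv), degassed toluene, 80 → 110 °C, sealed tube
Reagents that add atoms: none
Why: On heating, 5 should open by 4π electrocyclic reversion to vinylketene 22, which adds [2+2] to the electron-rich triple bond of 21 to give 23; a second 4π opening gives dienylketene 24, which cyclises to 25 and tautomerises to phenol 26 (Danheiser benzannulation of a cyclobutenone with an alkoxyalkyne). Ring A is closed by thermal disrotatory 6π electrocyclisation of 24, which re-forms the C8–C8a bond after the [2+2] step has made the two new skeletal bonds C4a–C8a and C5–C6. No stereocentre is created: the quaternary centre of 23 is transient, and C3, separated from the reacting carbons by the C4 methylene, should keep its R configuration under neutral heating. The step needs regioselectivity in the ketene–alkyne addition, which the polarisation of the ynol ether secures, since its nucleophilic carbon remote from oxygen bonds to the electrophilic ketene carbonyl carbon and so places the side chain next to the new hydroxyl and OMe on C5. It also needs chemoselectivity for the alkyne over the prenyl and chromene double bonds, which the far higher ketenophilicity of the ynol ether provides, and the methyl ynol ether has no beta hydrogen for retro-ene loss at these temperatures.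

Step 12
Reactants: 26 2-{(2R)-3-[(tert-butyldimethylsilyl)oxy]-2-Ar-propyl}-3,5-dimethoxy-4-(3-methylbut-2-en-1-yl)phenol
Product: 27 2-[(2R)-3-hydroxy-2-Ar-propyl]-3,5-dimethoxy-4-(3-methylbut-2-en-1-yl)phenol
Conditions: PPTS (cat.), MeOH, rt
Reagents that add atoms: none
Why: Selective acid-catalysed methanolysis, which removes a primary alkyl TBS ether far faster than an aryl TIPS ether, with an acid too weak to ionise the chromene or cyclise the prenyl group.

Step 13
Reactants: 27 2-[(2R)-3-hydroxy-2-Ar-propyl]-3,5-dimethoxy-4-(3-methylbut-2-en-1-yl)phenol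
Product: 29 Kanzonol I, via chroman silyl ether 28 (not isolated)
Conditions: PPh3, DIAD, THF (0.02 M), 0 °C → rt; then TBAF, THF, 0 °C; aq NH4Cl
Reagents that add atoms: none
Why: Mitsunobu etherification, in which the primary alcohol is activated as its alkoxyphosphonium ion and displaced by the C8a phenoxide in a 6-exo-tet closure at the non-stereogenic C2, leaves C3 untouched, and fluoride then cleaves the aryl silyl ether in the same flask to free the 4'-hydroxyl.

**Compound list**

1 | chloroacetaldehyde dimethyl acetal | COC(CCl)OC | starting material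
2 | prenyl bromide | CC(C)=CCBr | starting material
3 | sodium methoxyacetylide (NaC≡COMe) | COC#[C-].[Na+] | intermediate
4 | 1-methoxy-5-methylhex-4-en-1-yne | COC#CCC=C(C)C | intermediate
5 | 3-methoxy-2-(3-methylbut-2-en-1-yl)cyclobut-2-en-1-one | COC1=C(CC=C(C)C)C(=O)C1 | intermediate
6 | 4-bromoresorcinol | Oc1ccc(Br)c(O)c1 | starting material
7 | 2-bromo-5-[(triisopropylsilyl)oxy]phenol | Oc1cc(O[Si](C(C)C)(C(C)C)C(C)C)ccc1Br | intermediate
8 | 3-chloro-3-methylbut-1-yne | CC(C)(Cl)C#C | starting material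
9 | [4-bromo-3-(2-methylbut-3-yn-2-yloxy)phenoxy]triisopropylsilane | C#CC(C)(C)Oc1cc(O[Si](C(C)C)(C(C)C)C(C)C)ccc1Br | intermediate
10 | 2-bromo-6-(3-methylbuta-1,2-dien-1-yl)-5-[(triisopropylsilyl)oxy]phenol | CC(C)=C=Cc1c(O)c(Br)ccc1O[Si](C(C)C)(C(C)C)C(C)C | intermediate
11 | 2-bromo-6-(3-methylbut-2-en-1-ylidene)-5-[(triisopropylsilyl)oxy]cyclohexa-2,4-dien-1-one | CC(C)=CC=C1C(=O)C(Br)=CC=C1O[Si](C(C)C)(C(C)C)C(C)C | intermediate
12 | [(8-bromo-2,2-dimethyl-2H-chromen-5-yl)oxy]triisopropylsilane (Ar–Br) | CC1(C)C=Cc2c(O[Si](C(C)C)(C(C)C)C(C)C)ccc(Br)c2O1 | intermediate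
13 | {2,2-dimethyl-5-[(triisopropylsilyl)oxy]-2H-chromen-8-yl}lithium (Ar–Li) | [Li]c1ccc(O[Si](C(C)C)(C(C)C)C(C)C)c2C=CC(C)(C)Oc12 | intermediate
14 | lithium triisopropoxy(Ar)borate, Li[ArB(OiPr)3] | [Li+].CC(C)O[B-](OC(C)C)(OC(C)C)c1ccc(O[Si](C(C)C)(C(C)C)C(C)C)c2C=CC(C)(C)Oc12 | intermediate
15 | {2,2-dimethyl-5-[(triisopropylsilyl)oxy]-2H-chromen-8-yl}boronic acid | OB(O)c1ccc(O[Si](C(C)C)(C(C)C)C(C)C)c2C=CC(C)(C)Oc12 | intermediate
16 | furan-2(5H)-one | O=C1OCC=C1 | starting material
17 | (4R)-4-Ar-dihydrofuran-2(3H)-one | O=C1C[C@H](c2ccc(O[Si](C(C)C)(C(C)C)C(C)C)c3C=CC(C)(C)Oc23)CO1 | intermediate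
18 | (4R)-5-hydroxy-1-methoxy-4-Ar-pentan-2-one | COCC(=O)C[C@H](c1ccc(O[Si](C(C)C)(C(C)C)C(C)C)c2C=CC(C)(C)Oc12)CO | intermediate
19 | (4R)-5-[(tert-butyldimethylsilyl)oxy]-1-methoxy-4-Ar-pentan-2-one | COCC(=O)C[C@H](c1ccc(O[Si](C(C)C)(C(C)C)C(C)C)c2C=CC(C)(C)Oc12)CO[Si](C)(C)C(C)(C)C | intermediate
20 | (1Z,4R)-5-[(tert-butyldimethylsilyl)oxy]-1-methoxy-4-Ar-pent-1-en-2-yl trifluoromethanesulfonate | CO/C=C(\OS(=O)(=O)C(F)(F)F)C[C@H](c1ccc(O[Si](C(C)C)(C(C)C)C(C)C)c2C=CC(C)(C)Oc12)CO[Si](C)(C)C(C)(C)C | intermediate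
21 | tert-butyl{[(2R)-5-methoxy-2-Ar-pent-4-yn-1-yl]oxy}dimethylsilane | COC#CC[C@H](c1ccc(O[Si](C(C)C)(C(C)C)C(C)C)c2C=CC(C)(C)Oc12)CO[Si](C)(C)C(C)(C)C | intermediate
22 | 3-methoxy-2-(3-methylbut-2-en-1-yl)buta-1,3-dien-1-one | C=C(OC)C(CC=C(C)C)=C=O | intermediate
23 | 2-{(2R)-3-[(tert-butyldimethylsilyl)oxy]-2-Ar-propyl}-3-methoxy-4-(1-methoxyvinyl)-4-(3-methylbut-2-en-1-yl)cyclobut-2-en-1-one (both epimers at the ring quaternary carbon) | O=C1C(C[C@H](c2ccc(O[Si](C(C)C)(C(C)C)C(C)C)c3C=CC(C)(C)Oc23)CO[Si](C)(C)C(C)(C)C)=C(OC)C1(CC=C(C)C)C(OC)=C | intermediate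
24 | (3E)-2-{(2R)-3-[(tert-butyldimethylsilyl)oxy]-2-Ar-propyl}-3,5-dimethoxy-4-(3-methylbut-2-en-1-yl)hexa-1,3,5-trien-1-one | O=C=C(C[C@H](c1ccc(O[Si](C(C)C)(C(C)C)C(C)C)c2C=CC(C)(C)Oc12)CO[Si](C)(C)C(C)(C)C)/C(OC)=C(/CC=C(C)C)C(OC)=C | intermediate
25 | 2-{(2R)-3-[(tert-butyldimethylsilyl)oxy]-2-Ar-propyl}-3,5-dimethoxy-4-(3-methylbut-2-en-1-yl)cyclohexa-2,4-dien-1-one | O=C1CC(OC)=C(CC=C(C)C)C(OC)=C1C[C@H](c1ccc(O[Si](C(C)C)(C(C)C)C(C)C)c2C=CC(C)(C)Oc12)CO[Si](C)(C)C(C)(C)C | intermediate
26 | 2-{(2R)-3-[(tert-butyldimethylsilyl)oxy]-2-Ar-propyl}-3,5-dimethoxy-4-(3-methylbut-2-en-1-yl)phenol | Oc1cc(OC)c(CC=C(C)C)c(OC)c1C[C@H](c1ccc(O[Si](C(C)C)(C(C)C)C(C)C)c2C=CC(C)(C)Oc12)CO[Si](C)(C)C(C)(C)C | intermediate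
27 | 2-[(2R)-3-hydroxy-2-Ar-propyl]-3,5-dimethoxy-4-(3-methylbut-2-en-1-yl)phenol | Oc1cc(OC)c(CC=C(C)C)c(OC)c1C[C@H](c1ccc(O[Si](C(C)C)(C(C)C)C(C)C)c2C=CC(C)(C)Oc12)CO | intermediate
28 | ({8-[(3R)-5,7-dimethoxy-6-(3-methylbut-2-en-1-yl)chroman-3-yl]-2,2-dimethyl-2H-chromen-5-yl}oxy)triisopropylsilane | COc1cc2c(c(OC)c1CC=C(C)C)C[C@H](c1ccc(O[Si](C(C)C)(C(C)C)C(C)C)c3c1OC(C)(C)C=C3)CO2 | intermediate
29 | Kanzonol I, 8-[(3R)-5,7-dimethoxy-6-(3-methylbut-2-en-1-yl)chroman-3-yl]-2,2-dimethyl-2H-chromen-5-ol | COc1cc2c(c(OC)c1CC=C(C)C)C[C@H](c1ccc(O)c3c1OC(C)(C)C=C3)CO2 | target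

**Step count.** Total: 13 steps (steps 1–2 make the cyclobutenone, steps 3–10 the ynol ether, steps 11–13 the endgame). Longest linear sequence: 11 steps (steps 3–13, from 4-bromoresorcinol 6).

**Steps most likely to fail**

1. Step 11. The donor-stabilised cyclobutenone may open too slowly, so that thermal decomposition of the ynol ether or acylation of the new phenol by a second ketene molecule overtakes the cascade. The fallback makes the same vinylketene at room temperature by photochemical Wolff rearrangement. It sets out from ynol ether 21 and comes back at vinylketene 22 and hence at phenol 26. Commercial 5-methylhex-4-enoic acid is converted (carbonyldiimidazole, MeNHOMe·HCl) into N-methoxy-N,5-dimethylhex-4-enamide F1. This is treated with 1-methoxyvinyllithium F2 (methyl vinyl ether, t-BuLi, THF) to give 2-methoxy-7-methylocta-1,6-dien-3-one F3. Detrifluoroacetylative diazo transfer follows: LiN(SiMe3)2 and CF3CO2CH2CF3 give the trifluoroacetyl ketone 1,1,1-trifluoro-5-methoxy-3-(3-methylbut-2-en-1-yl)hex-5-ene-2,4-dione F4, which is not isolated, and MsN3, Et3N and water then give 4-diazo-2-methoxy-7-methylocta-1,6-dien-3-one F5. Irradiation of F5 at 365 nm with 21 in 1,2-dichloroethane at rt should release 22, which enters the same cascade; brief warming to 80 °C should complete conversion to 26.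

2. Step 10. Regiocontrol may be lost in the enolisation (deprotonation on the C4 side), or the triflate may form with the wrong geometry so that anti elimination is blocked. The fallback brings in the MeO–C≡C unit intact and needs no enolisation. It sets out from lactone 17 and comes back at ynol ether 21.
   - Lactone 17 is saponified (LiOH, THF/H2O) to lithium (3R)-4-hydroxy-3-Ar-butanoate F6.
   - F6 is silylated on both oxygens (TBSCl, imidazole, DMF) to tert-butyldimethylsilyl (3R)-4-[(tert-butyldimethylsilyl)oxy]-3-Ar-butanoate F7.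
   - The silyl ester of F7 is cleaved (K2CO3, MeOH/H2O) to (3R)-4-[(tert-butyldimethylsilyl)oxy]-3-Ar-butanoic acid F8.
   - Barton decarboxylative iodination follows: esterification with N-hydroxypyridine-2-thione (DCC, DMAP, dark) gives the thiohydroxamate ester 2-thioxopyridin-1(2H)-yl (3R)-4-[(tert-butyldimethylsilyl)oxy]-3-Ar-butanoate F9, and CHI3 with visible light then gives tert-butyl{[(2R)-3-iodo-2-Ar-propyl]oxy}dimethylsilane F10.
   - F10 is alkylated in THF/HMPA with lithium methoxyacetylide F11 (from acetal 1 and LiNEt2) to give 21.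

3. Step 7. Protodeboronation of the electron-rich ortho-alkoxy boronic acid may outrun the slow insertion into the sluggish five-membered acceptor, or facial discrimination may be incomplete with the ortho-substituted aryl group. The fallback separates C–C bond formation from stereocontrol. It sets out from boronic acid 15 and comes back at lactone 17. Suzuki–Miyaura coupling of 15 with commercial 4-bromofuran-2(5H)-one (Pd(OAc)2, SPhos, K3PO4, THF/H2O, rt) gives 4-Ar-furan-2(5H)-one F12. Asymmetric copper hydride conjugate reduction (Cu(OAc)2·H2O, p-tol-BINAP, polymethylhydrosiloxane, t-BuOH, toluene, rt; ligand antipode chosen to give R) should then deliver 17 without touching the chromene double bond.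

**Further compounds**

F1 | step 11 | N-methoxy-N,5-dimethylhex-4-enamide | CON(C)C(=O)CCC=C(C)C
F2 | step 11 | 1-methoxyvinyllithium | [Li]C(=C)OC
F3 | step 11 | 2-methoxy-7-methylocta-1,6-dien-3-one | C=C(OC)C(=O)CCC=C(C)C
F4 | step 11 | 1,1,1-trifluoro-5-methoxy-3-(3-methylbut-2-en-1-yl)hex-5-ene-2,4-dione | C=C(OC)C(=O)C(CC=C(C)C)C(=O)C(F)(F)F
F5 | step 11 | 4-diazo-2-methoxy-7-methylocta-1,6-dien-3-one | C=C(OC)C(=O)C(=[N+]=[N-])CC=C(C)C
F6 | step 10 | lithium (3R)-4-hydroxy-3-Ar-butanoate | [Li+].[O-]C(=O)C[C@H](c1ccc(O[Si](C(C)C)(C(C)C)C(C)C)c2C=CC(C)(C)Oc12)CO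
F7 | step 10 | tert-butyldimethylsilyl (3R)-4-[(tert-butyldimethylsilyl)oxy]-3-Ar-butanoate | CC(C)(C)[Si](C)(C)OC(=O)C[C@H](c1ccc(O[Si](C(C)C)(C(C)C)C(C)C)c2C=CC(C)(C)Oc12)CO[Si](C)(C)C(C)(C)C
F8 | step 10 | (3R)-4-[(tert-butyldimethylsilyl)oxy]-3-Ar-butanoic acid | OC(=O)C[C@H](c1ccc(O[Si](C(C)C)(C(C)C)C(C)C)c2C=CC(C)(C)Oc12)CO[Si](C)(C)C(C)(C)C
F9 | step 10 | 2-thioxopyridin-1(2H)-yl (3R)-4-[(tert-butyldimethylsilyl)oxy]-3-Ar-butanoate | S=c1ccccn1OC(=O)C[C@H](c1ccc(O[Si](C(C)C)(C(C)C)C(C)C)c2C=CC(C)(C)Oc12)CO[Si](C)(C)C(C)(C)C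
F10 | step 10 | tert-butyl{[(2R)-3-iodo-2-Ar-propyl]oxy}dimethylsilane | IC[C@H](c1ccc(O[Si](C(C)C)(C(C)C)C(C)C)c2C=CC(C)(C)Oc12)CO[Si](C)(C)C(C)(C)C
F11 | step 10 | lithium methoxyacetylide (LiC≡COMe) | COC#[C-].[Li+]
F12 | step 7 | 4-Ar-furan-2(5H)-one | O=C1C=C(c2ccc(O[Si](C(C)C)(C(C)C)C(C)C)c3C=CC(C)(C)Oc23)CO1
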